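A direct plan would join the two rings at the ether oxygen: 2-bromo-6-methoxyphenol A1 would be O-arylated with the aryl donor (2-methoxyphenyl)(2,4,6-trimethoxyphenyl)iodonium tosylate A2 to give 1-bromo-3-methoxy-2-(2-methoxyphenoxy)benzene A3, and double demethylation to 3-bromo-2-(2-hydroxyphenoxy)phenol A4 followed by a fourfold bromination would finish. Its weakest steps would be:
- the making of the aryl donor A2, which would add a step and a sacrificial arene but no complexity;
- the C–O coupling of A1 to A3, in which a di-ortho-substituted phenoxide would have to take up an ortho-substituted aryl group, so that congestion and transfer of the wrong aryl group would threaten;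
- the fourfold bromination of A4, which would place four of the five bromines in one step on two rings at once and would have to stop there although the ether oxygen activates the positions left.

**Strategy.** The route would not couple two arenes at oxygen. The ether oxygen would first be bound to an sp3 carbon, as a (bromophenoxy)acetic acid that is brominated while still monocyclic. Ring A (the 3,5-dibromo-2-hydroxyphenoxy ring) would then be built on it: the bis-silyl ketene acetal of that acid supplies C1' and C2' with both oxygens, and 3,5-dibromo-2-pyrone supplies C3'–C6' with both bromines. One cycloaddition, CO2 extrusion and silanol loss would form two C–C bonds, the aromatic ring and the 2'-OH in its place. No aryl donor, no O-arylation and no bromination of a diaryl ether would remain.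

Key step: step 4

Remark: 3,5-dibromo-2H-pyran-2-one (8) is taken as a purchasable compound; the non-aromatic intermediates of step 4 are racemic and converge on the achiral target.

Step 1
Reactants: 1 2-bromo-6-methoxyphenol; 2 tert-butyl bromoacetate
Product: 3 tert-butyl 2-(2-bromo-6-methoxyphenoxy)acetate
Conditions: K2CO3 (1.5 equiv), acetone, 56 °C, 6 h
Reagents that add atoms: none
Why: Williamson ether synthesis; an α-bromo ester is among the fastest SN2 electrophiles, so the di-ortho-substituted phenoxide should alkylate cleanly at oxygen, and the ether oxygen of the target is thereby bound to an sp3 carbon instead of to an arene.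

Step 2
Reactants: 3 tert-butyl 2-(2-bromo-6-methoxyphenoxy)acetate
Product: 5 2-(2,3,5-tribromo-6-hydroxyphenoxy)acetic acid, via 2-(2-bromo-6-hydroxyphenoxy)acetic acid 4 (not isolated)
Conditions: BBr3 (2.5 equiv), CH2Cl2, −78 → 0 °C; H2O, EtOAc extraction; then Br2 (2.05 equiv), AcOH, rt, 2 h; aq Na2S2O3
Reagents that add atoms: bromine, BrBr
Why: Lewis-acid ether cleavage with BBr3 should remove the methyl group and the tert-butyl ester while the least basic oxygen (the aryloxyacetic one) survives at or below 0 °C; the free OH then directs electrophilic aromatic bromination to its para and ortho positions (C3 and C5 of the phenoxy ring) on a monocyclic substrate, C4 being meta to OH and flanked by two bromines.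

Step 3
Reactants: 5 2-(2,3,5-tribromo-6-hydroxyphenoxy)acetic acid
Product: 7 1,1-bis(trimethylsilyloxy)-2-[2,3,5-tribromo-6-(trimethylsilyloxy)phenoxy]ethene, via trimethylsilyl 2-[2,3,5-tribromo-6-(trimethylsilyloxy)phenoxy]acetate 6 (not isolated)
Conditions: Me3SiCl (2.2 equiv), Et3N (2.3 equiv), THF, 0 °C → rt; then Me3SiCl (1.5 equiv), LiN(SiMe3)2 (1.2 equiv), −78 → 0 °C; evaporation, pentane, filtration under argon; used crude
Reagents that add atoms: chlorotrimethylsilane, C[Si](C)(C)Cl
Why: O-silylation of the phenol and the acid, then enolisation of the silyl ester with internal silyl chloride trapping (bis-silyl ketene acetal formation of the Ainsworth type); the hindered, weakly basic silylamide at −78 °C is chosen so that the ring C–H between two bromines should not be metalated, and the two identical silyloxy groups leave no alkene geometry to control.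

Step 4
Reactants: 7 1,1-bis(trimethylsilyloxy)-2-[2,3,5-tribromo-6-(trimethylsilyloxy)phenoxy]ethene (1.3 equiv); 8 3,5-dibromo-2H-pyran-2-one
Product: 12 3,4,6-tribromo-2-(3,5-dibromo-2-hydroxyphenoxy)phenol (target), via bridged lactone cycloadduct 9 (not isolated), via cyclohexadiene ketal 10 (not isolated), via bis(trimethylsilyl) ether 11 (not isolated)
Conditions: toluene, 60 °C, then 110 °C until CO2 evolution ends; then 1 M HCl, THF, rt
Reagents that add atoms: none
Why: Inverse-electron-demand Diels–Alder reaction of the electron-poor diene 8 with the electron-rich ketene acetal 7, of the kind known for 3,5-dibromo-2-pyrone with enol ethers and for 2-pyrones with ketene acetals (pyrone benzannulation). The only ring closed is ring A, by an intermolecular and probably asynchronous (4+2) cycloaddition in which the nucleophilic CH(OAr) carbon of 7 bonds to the electrophilic C6 of 8 and the acetal carbon to C3. Retro-(4+2) loss of CO2 from bridged lactone 9 should give diene 10, and 1,2-elimination of Me3SiOH should aromatise it to 11; the aryloxy group is retained because the neighbouring ketal carbon carries no hydrogen that could leave with it. The step needs regioselectivity only: two silyloxy donors on one carbon polarise 7 far more strongly than the twisted, electron-poor aryloxy group on the other, so the oxygen that becomes the 2'-OH should end next to C3'–Br and the ether oxygen next to C6'–H. The stereocentres of 9 and 10 (racemic, endo/exo) vanish on aromatisation, and aqueous acid then frees both phenols.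

**Compound list**
1 | 2-bromo-6-methoxyphenol | COc1cccc(Br)c1O | starting material
2 | tert-butyl bromoacetate | CC(C)(C)OC(=O)CBr | starting material
3 | tert-butyl 2-(2-bromo-6-methoxyphenoxy)acetate | COc1cccc(Br)c1OCC(=O)OC(C)(C)C | intermediate
4 | 2-(2-bromo-6-hydroxyphenoxy)acetic acid | OC(=O)COc1c(O)cccc1Br | intermediate
5 | 2-(2,3,5-tribromo-6-hydroxyphenoxy)acetic acid | OC(=O)COc1c(O)c(Br)cc(Br)c1Br | intermediate
6 | trimethylsilyl 2-[2,3,5-tribromo-6-(trimethylsilyloxy)phenoxy]acetate | C[Si](C)(C)OC(=O)COc1c(O[Si](C)(C)C)c(Br)cc(Br)c1Br | intermediate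
7 | 1,1-bis(trimethylsilyloxy)-2-[2,3,5-tribromo-6-(trimethylsilyloxy)phenoxy]ethene | C[Si](C)(C)OC(O[Si](C)(C)C)=COc1c(O[Si](C)(C)C)c(Br)cc(Br)c1Br | intermediate
8 | 3,5-dibromo-2H-pyran-2-one | O=C1OC=C(Br)C=C1Br | starting material
9 | 4,7-dibromo-5,5-bis(trimethylsilyloxy)-6-[2,3,5-tribromo-6-(trimethylsilyloxy)phenoxy]-2-oxabicyclo[2.2.2]oct-7-en-3-one (racemic, endo/exo mixture) | O=C1OC2C(Br)=CC1(Br)C(O[Si](C)(C)C)(O[Si](C)(C)C)C2Oc1c(O[Si](C)(C)C)c(Br)cc(Br)c1Br | intermediate
10 | 1,3-dibromo-6,6-bis(trimethylsilyloxy)-5-[2,3,5-tribromo-6-(trimethylsilyloxy)phenoxy]cyclohexa-1,3-diene (racemic) | C[Si](C)(C)OC1(O[Si](C)(C)C)C(Br)=CC(Br)=CC1Oc1c(O[Si](C)(C)C)c(Br)cc(Br)c1Br | intermediate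
11 | [2,4-dibromo-6-[2,3,5-tribromo-6-(trimethylsilyloxy)phenoxy]phenoxy]trimethylsilane (bis-silyl ether of 12) | C[Si](C)(C)Oc1c(Br)cc(Br)cc1Oc1c(O[Si](C)(C)C)c(Br)cc(Br)c1Br | intermediate
12 | 3,4,6-tribromo-2-(3,5-dibromo-2-hydroxyphenoxy)phenol | Oc1c(Br)cc(Br)cc1Oc1c(O)c(Br)cc(Br)c1Br | target

**Count**
Total steps: 4. Longest linear sequence: 4 (1 → 3 → 5 → 7 → 12).

**Steps most likely to fail**

1. Step 4. The second C–C bond joins two fully substituted carbons (C3 of 8 with its bromine, and the ketal carbon), so ring closure may be slow and silyl transfer in a Michael-type adduct or decay of the ketene acetal may take over. The fallback would set out from 1 and come back at 12 by known chemistry. Nucleophilic aromatic substitution of 2,4-dibromo-6-fluorobenzaldehyde F1 by 1 (K2CO3, DMAc, 100 °C) would give 2,4-dibromo-6-(2-bromo-6-methoxyphenoxy)benzaldehyde F2. Baeyer–Villiger (Dakin-type) oxidation with mCPBA would give 2,4-dibromo-6-(2-bromo-6-methoxyphenoxy)phenyl formate F3, and K2CO3/MeOH would free 2,4-dibromo-6-(2-bromo-6-methoxyphenoxy)phenol F4. BBr3 would demethylate it to 3-bromo-2-(3,5-dibromo-2-hydroxyphenoxy)phenol F5. Br2 (2.05 equiv, AcOH) would then brominate only the ring whose OH still has free ortho and para positions, giving 12.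

2. Step 3. The silylamide may metalate the ring C–H between two bromines (with halogen migration), or the water-sensitive bis-silyl ketene acetal may be lost by protodesilylation on handling. The fallback would set out from 5 and come back at 12 without any strong base. Lactonisation with (CF3CO)2O in CH2Cl2 would give 5,6,8-tribromo-1,4-benzodioxin-2(3H)-one F6. Soft enolisation with t-BuMe2SiOSO2CF3/Et3N would give the cyclic ketene acetal tert-butyl(dimethyl)[(5,6,8-tribromo-1,4-benzodioxin-2-yl)oxy]silane F7. With 8 in toluene at 60–80 °C, F7 should add to give the racemic bridged lactone cycloadduct F8. Bu4NF/AcOH would then cleave the silyl ketal of F8, the tribromophenoxide would be expelled, and warming would extrude CO2 and tautomerise the dienone to 12.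

3. Step 2. Boron chelation between the two ortho oxygens may cleave the aryloxyacetic C–O bond together with the methyl ether, or bromination may run past two bromines. The fallback would set out from 2 and come back at 4, with the phenol unveiled by oxidation instead of ether cleavage. Alkylation of 3-bromo-2-hydroxybenzaldehyde F9 with 2 (K2CO3, acetone, rt) would give tert-butyl 2-(2-bromo-6-formylphenoxy)acetate F10. mCPBA would convert it to tert-butyl 2-[2-bromo-6-(formyloxy)phenoxy]acetate F11, and KHCO3/MeOH would give tert-butyl 2-(2-bromo-6-hydroxyphenoxy)acetate F12. CF3CO2H in CH2Cl2 would cleave the ester to 4, which would be brominated as in the second half of step 2, if need be with the bromine added in portions at 0 °C.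

**Further compounds**
F1 | step 4 | 2,4-dibromo-6-fluorobenzaldehyde | O=Cc1c(F)cc(Br)cc1Br
F2 | step 4 | 2,4-dibromo-6-(2-bromo-6-methoxyphenoxy)benzaldehyde | COc1cccc(Br)c1Oc1cc(Br)cc(Br)c1C=O
F3 | step 4 | 2,4-dibromo-6-(2-bromo-6-methoxyphenoxy)phenyl formate | COc1cccc(Br)c1Oc1cc(Br)cc(Br)c1OC=O
F4 | step 4 | 2,4-dibromo-6-(2-bromo-6-methoxyphenoxy)phenol | COc1cccc(Br)c1Oc1cc(Br)cc(Br)c1O
F5 | step 4 | 3-bromo-2-(3,5-dibromo-2-hydroxyphenoxy)phenol | Oc1cccc(Br)c1Oc1cc(Br)cc(Br)c1O
F6 | step 3 | 5,6,8-tribromo-1,4-benzodioxin-2(3H)-one | O=C1COc2c(Br)c(Br)cc(Br)c2O1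
F7 | step 3 | tert-butyl(dimethyl)[(5,6,8-tribromo-1,4-benzodioxin-2-yl)oxy]silane | CC(C)(C)[Si](C)(C)OC1=COc2c(Br)c(Br)cc(Br)c2O1
F8 | step 3 | bridged lactone cycloadduct of F7 and 8 (racemic) | O=C1OC2C(Br)=CC1(Br)C3(O[Si](C)(C)C(C)(C)C)Oc4c(Br)cc(Br)c(Br)c4OC23
F9 | step 2 | 3-bromo-2-hydroxybenzaldehyde | O=Cc1cccc(Br)c1O
F10 | step 2 | tert-butyl 2-(2-bromo-6-formylphenoxy)acetate | CC(C)(C)OC(=O)COc1c(Br)cccc1C=O
F11 | step 2 | tert-butyl 2-[2-bromo-6-(formyloxy)phenoxy]acetate | CC(C)(C)OC(=O)COc1c(Br)cccc1OC=O
F12 | step 2 | tert-butyl 2-(2-bromo-6-hydroxyphenoxy)acetate | CC(C)(C)OC(=O)COc1c(O)cccc1Br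
A1 | direct plan | 2-bromo-6-methoxyphenol | COc1cccc(Br)c1O
A2 | direct plan | (2-methoxyphenyl)(2,4,6-trimethoxyphenyl)iodonium tosylate | COc1ccccc1[I+]c1c(OC)cc(OC)cc1OC.Cc1ccc(cc1)S(=O)(=O)[O-]
A3 | direct plan | 1-bromo-3-methoxy-2-(2-methoxyphenoxy)benzene | COc1ccccc1Oc1c(OC)cccc1Br
A4 | direct plan | 3-bromo-2-(2-hydroxyphenoxy)phenol | Oc1ccccc1Oc1c(O)cccc1Br
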